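**Retrosynthetic overview**
- Target acid ⇐ methyl ester ⇐ 6-exo oxa-Michael closure (C3–O bond, sets C3) of a tertiary allylic hydroperoxide onto an E-enoate, itself made by Wittig opening of a peroxy-lactol.
- C6–C7 bond ⇐ alkenyltrifluoroborate + cyclic peroxycarbenium ion (sets the quaternary C6; proposed new method).
- 1,2-Dioxane (the only ring) ⇐ aerobic cobalt-catalysed radical ring expansion of a 2-silyloxycyclobutanol; C4 comes from desymmetrised 3-ethylcyclobutanone.
- Side chain ⇐ Rh/BINAP conjugate alkenylation (C10), ester → alkyne, syn-ethylcupration/iodination, I → BF3K.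
- Ring order: cyclobutane (bought) → 1,2-dioxane by ring expansion (step 4) → opened at C3–O and re-closed in step 10.

Assumption: 1, 8 and 9 are bought; if the chiral lithium amide (step 1) or BINAP (step 5) induces the opposite sense to that written, its antipode is used.
Dioxane ring atoms are numbered as in the target throughout (O1, O2, C3 carrying the acetic acid arm, C4, C5, C6).

**Step 1**
Reactants: 1 3-ethylcyclobutan-1-one
Product: 2 tert-butyl{[(3R)-3-ethylcyclobut-1-en-1-yl]oxy}dimethylsilane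
Conditions: (S,S)-(PhMeCH)2NH, n-BuLi, LiCl, THF, −100 °C; TBSOTf, −100 → −78 °C
Reagents that add atoms: tert-butyldimethylsilyl trifluoromethanesulfonate (CC(C)(C)[Si](C)(C)OS(=O)(=O)C(F)(F)F)
Why: Enantiotopos-selective deprotonation of the prochiral ketone by the C2-symmetric chiral lithium amide (asymmetric desymmetrisation) and O-silylation fix the ethyl-bearing stereocentre as R, which later becomes C4 of the dioxane.

**Step 2**
Reactants: 2 tert-butyl{[(3R)-3-ethylcyclobut-1-en-1-yl]oxy}dimethylsilane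
Product: 4 (2S,3R)-2-[(tert-butyldimethylsilyl)oxy]-3-ethylcyclobutan-1-one, via silyloxy oxirane 3 (not isolated)
Conditions: DMDO (acetone), CH2Cl2, −78 → 0 °C; then 23 °C
Reagents that add atoms: dimethyldioxirane (CC1(C)OO1)
Why: Rubottom oxidation, in which DMDO epoxidises the enol ether anti to the ethyl group and the silyloxy oxirane opens with 1,4-silyl shift to the α-silyloxy ketone; the new C2 centre is erased in step 4, so its configuration does not matter.

**Step 3**
Reactants: 4 (2S,3R)-2-[(tert-butyldimethylsilyl)oxy]-3-ethylcyclobutan-1-one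
Product: 5 (2S,3R)-2-[(tert-butyldimethylsilyl)oxy]-1,3-diethylcyclobutan-1-ol (both C1 epimers)
Conditions: EtMgBr, Et2O, −78 °C; then H2O
Reagents that add atoms: ethylmagnesium bromide (CC[Mg]Br)
Why: Grignard 1,2-addition to the strained, electrophilic cyclobutanone gives the tertiary cyclobutanol, and either C1 epimer serves because C1 becomes the hemiketal carbon.

**Step 4**
Reactants: 5 (2S,3R)-2-[(tert-butyldimethylsilyl)oxy]-1,3-diethylcyclobutan-1-ol
Product: 7 (4R)-3-[(tert-butyldimethylsilyl)oxy]-4,6-diethyl-1,2-dioxan-6-ol (mixture at C3 and C6), via hydroperoxy ketone 6 (not isolated)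
Conditions: Co(acac)2 (10 mol %), O2 (1 atm), ClCH2CH2Cl, 40 °C
Reagents that add atoms: dioxygen (O=O)
Why: Cobalt-catalysed aerobic radical ring expansion of a cyclobutanol, in which the trivalent cobalt alkoxide gives an alkoxy radical, β-scission goes toward the silyloxy-bearing carbon (stabilised α-oxy radical, strain release), O2 is captured and hydroperoxide 6 closes on the ethyl ketone; both former carbinol centres become exchangeable (hemi)ketal carbons and the ethyl-bearing centre is untouched (C4, R).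

**Step 5**
Reactants: 8 methyl (2E)-pent-2-enoate; 9 (1E)-but-1-en-1-ylboronic acid
Product: 10 methyl (3R,4E)-3-ethylhept-4-enoate
Conditions: [Rh(OH)((S)-binap)]2 (1.5 mol %), 9 (2.5 equiv), dioxane/H2O 10:1, 40 °C
Reagents that add atoms: none
Why: Hayashi–Miyaura asymmetric 1,4-addition, in which the alkenyl group is transferred from BINAP-bound monovalent rhodium to one face of the enoate with retention of E geometry, setting the future C10 stereocentre (R).

**Step 6**
Reactants: 10 methyl (3R,4E)-3-ethylhept-4-enoate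
Product: 12 (4R,5E)-4-ethyloct-5-en-1-yne, via aldehyde 11 (not isolated)
Conditions: i-Bu2AlH, CH2Cl2, −78 °C; then MeOH, K2CO3, MeC(O)C(N2)P(O)(OMe)2, −78 → 23 °C
Reagents that add atoms: dimethyl (1-diazo-2-oxopropyl)phosphonate (CC(=O)C(=[N+]=[N-])P(=O)(OC)OC)
Why: Partial reduction to the aluminium hemiacetal and in-situ Ohira–Bestmann (Seyferth–Gilbert) homologation of the released aldehyde give the terminal alkyne without touching the β-stereocentre.

**Step 7**
Reactants: 12 (4R,5E)-4-ethyloct-5-en-1-yne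
Product: 14 (1E,4R,5E)-2,4-diethyl-1-iodoocta-1,5-diene, via alkenylcopper 13 (not isolated)
Conditions: EtMgBr, CuBr·SMe2, Et2O/Me2S, −45 °C; 12, −25 °C; then I2, −40 → 0 °C
Reagents that add atoms: ethylmagnesium bromide (CC[Mg]Br); iodine (II)
Why: Normant carbocupration, in which ethylcopper adds syn across the terminal alkyne with copper on the terminal carbon and iodinolysis proceeds with retention, so iodine ends cis to the new ethyl group as required for the C7=C8 geometry.

**Step 8**
Reactants: 14 (1E,4R,5E)-2,4-diethyl-1-iodoocta-1,5-diene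
Product: 17 potassium [(1E,4R,5E)-2,4-diethylocta-1,5-dien-1-yl]trifluoroborate, via alkenyllithium 15 (not isolated), via lithium triisopropoxyborate 16 (not isolated)
Conditions: t-BuLi (2 equiv), Et2O, −78 °C; B(Oi-Pr)3; then aq. KHF2, 0 → 23 °C
Reagents that add atoms: triisopropyl borate (CC(C)OB(OC(C)C)OC(C)C); potassium hydrogen difluoride ([K+].[F-].F)
Why: Iodine–lithium exchange with retention of alkene geometry, borylation and fluoride exchange give the bench-stable alkenyltrifluoroborate.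

**Step 9**
Reactants: 7 (4R)-3-[(tert-butyldimethylsilyl)oxy]-4,6-diethyl-1,2-dioxan-6-ol; 17 potassium [(1E,4R,5E)-2,4-diethylocta-1,5-dien-1-yl]trifluoroborate
Product: 19 tert-butyl({(4R,6S)-6-[(1E,4R,5E)-2,4-diethylocta-1,5-dien-1-yl]-4,6-diethyl-1,2-dioxan-3-yl}oxy)dimethylsilane (both C3 epimers), via alkenyldifluoroborane 18 (not isolated)
Conditions: 17 (2 equiv), BF3·OEt2 (2 equiv), MeCN/CH2Cl2, −78 → −30 °C
Reagents that add atoms: none
Why: Proposed new method: BF3·OEt2 turns 17 into alkenyldifluoroborane 18, which binds the C6 hemiketal hydroxyl, ionises it to the cyclic peroxycarbenium ion and transfers the alkenyl group by ipso attack (β-boryl cation, E geometry retained) along the axial trajectory of the half-chair that keeps the C4 ethyl pseudoequatorial, so the C6–C7 bond forms trans to the C4 ethyl (6S) while the less ionisable C3 silyl acetal is spared; the closest known reactions are the BF3-promoted addition of alkenyl- and alkynyltrifluoroborates to oxocarbenium ions from O,O-acetals and the Lewis acid-mediated substitution of peroxyketals by allylsilanes and silyl enol ethers through peroxycarbenium ions.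

**Step 10**
Reactants: 19 tert-butyl({(4R,6S)-6-[(1E,4R,5E)-2,4-diethylocta-1,5-dien-1-yl]-4,6-diethyl-1,2-dioxan-3-yl}oxy)dimethylsilane
Product: 22 methyl 2-{(3S,4R,6S)-6-[(1E,4R,5E)-2,4-diethylocta-1,5-dien-1-yl]-4,6-diethyl-1,2-dioxan-3-yl}acetate, via peroxy lactol 20 (not isolated), via hydroperoxy enoate 21 (not isolated)
Conditions: TBAF, AcOH (1:1), THF, 0 °C; then Ph3P=CHCO2Me (3 equiv), 23 °C; then Et2NH, CF3CH2OH, 23 °C
Reagents that add atoms: methyl (triphenylphosphoranylidene)acetate (COC(=O)C=P(c1ccccc1)(c1ccccc1)c1ccccc1)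
Why: Buffered fluoride unmasks peroxy-lactol 20, its open hydroperoxy aldehyde form undergoes E-selective Wittig olefination with the stabilised ylide, and amine-promoted 6-exo oxa-Michael addition of the tertiary hydroperoxide of 21 closes the ring through a chair transition state with the C4 ethyl and the enoate equatorial (minimal allylic 1,3-strain), placing the acetate arm trans to the C4 ethyl (3S) with C6 untouched.

**Step 11**
Reactants: 22 methyl 2-{(3S,4R,6S)-6-[(1E,4R,5E)-2,4-diethylocta-1,5-dien-1-yl]-4,6-diethyl-1,2-dioxan-3-yl}acetate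
Product: 23 2-{(3S,4R,6S)-6-[(1E,4R,5E)-2,4-diethylocta-1,5-dien-1-yl]-4,6-diethyl-1,2-dioxan-3-yl}acetic acid
Conditions: LiOH, THF/MeOH/H2O, 0 → 23 °C; then 0.5 M HCl to pH 4, 0 °C
Reagents that add atoms: lithium hydroxide ([Li+].[OH-])
Why: Saponification of the methyl ester under mild conditions that dialkyl peroxides tolerate gives the acid without affecting any stereocentre.

**Compound list**
1 | 3-ethylcyclobutan-1-one | CCC1CC(=O)C1 | starting material
2 | tert-butyl{[(3R)-3-ethylcyclobut-1-en-1-yl]oxy}dimethylsilane | CC[C@H]1C=C(O[Si](C)(C)C(C)(C)C)C1 | intermediate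
3 | (3R)-1-[(tert-butyldimethylsilyl)oxy]-3-ethyl-5-oxabicyclo[2.1.0]pentane, oxirane oxygen anti to ethyl | CC(C)(C)[Si](C)(C)O[C@@]12C[C@@H](CC)[C@@H]1O2 | intermediate
4 | (2S,3R)-2-[(tert-butyldimethylsilyl)oxy]-3-ethylcyclobutan-1-one | O=C1C[C@@H](CC)[C@@H]1O[Si](C)(C)C(C)(C)C | intermediate
5 | (2S,3R)-2-[(tert-butyldimethylsilyl)oxy]-1,3-diethylcyclobutan-1-ol, both C1 epimers | CCC1(O)C[C@@H](CC)[C@@H]1O[Si](C)(C)C(C)(C)C | intermediate
6 | (5R)-6-[(tert-butyldimethylsilyl)oxy]-5-ethyl-6-hydroperoxyhexan-3-one | CCC(=O)C[C@@H](CC)C(OO)O[Si](C)(C)C(C)(C)C | intermediate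
7 | (4R)-3-[(tert-butyldimethylsilyl)oxy]-4,6-diethyl-1,2-dioxan-6-ol, mixture at C3 and C6 | CCC1(O)C[C@@H](CC)C(O[Si](C)(C)C(C)(C)C)OO1 | intermediate
8 | methyl (2E)-pent-2-enoate | CC/C=C/C(=O)OC | starting material
9 | (1E)-but-1-en-1-ylboronic acid | CC/C=C/B(O)O | starting material
10 | methyl (3R,4E)-3-ethylhept-4-enoate | CC/C=C/[C@H](CC)CC(=O)OC | intermediate
11 | (3R,4E)-3-ethylhept-4-enal | CC/C=C/[C@H](CC)CC=O | intermediate
12 | (4R,5E)-4-ethyloct-5-en-1-yne | CC/C=C/[C@H](CC)CC#C | intermediate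
13 | [(1E,4R,5E)-2,4-diethylocta-1,5-dien-1-yl]copper | CC/C=C/[C@H](CC)C/C(=C/[Cu])CC | intermediate
14 | (1E,4R,5E)-2,4-diethyl-1-iodoocta-1,5-diene | CC/C=C/[C@H](CC)C/C(=C/I)CC | intermediate
15 | [(1E,4R,5E)-2,4-diethylocta-1,5-dien-1-yl]lithium | CC/C=C/[C@H](CC)C/C(=C/[Li])CC | intermediate
16 | lithium [(1E,4R,5E)-2,4-diethylocta-1,5-dien-1-yl]tri(propan-2-yloxy)borate | CC/C=C/[C@H](CC)C/C(=C/[B-](OC(C)C)(OC(C)C)OC(C)C)CC.[Li+] | intermediate
17 | potassium [(1E,4R,5E)-2,4-diethylocta-1,5-dien-1-yl]trifluoroborate | CC/C=C/[C@H](CC)C/C(=C/[B-](F)(F)F)CC.[K+] | intermediate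
18 | [(1E,4R,5E)-2,4-diethylocta-1,5-dien-1-yl]difluoroborane | CC/C=C/[C@H](CC)C/C(=C/B(F)F)CC | intermediate
19 | tert-butyl({(4R,6S)-6-[(1E,4R,5E)-2,4-diethylocta-1,5-dien-1-yl]-4,6-diethyl-1,2-dioxan-3-yl}oxy)dimethylsilane, both C3 epimers | CC/C=C/[C@H](CC)C/C(=C/[C@]1(CC)C[C@@H](CC)C(O[Si](C)(C)C(C)(C)C)OO1)CC | intermediate
20 | (4R,6S)-6-[(1E,4R,5E)-2,4-diethylocta-1,5-dien-1-yl]-4,6-diethyl-1,2-dioxan-3-ol | CC/C=C/[C@H](CC)C/C(=C/[C@]1(CC)C[C@@H](CC)C(O)OO1)CC | intermediate
21 | methyl (2E,4R,6S,7E,10R,11E)-4,6,8,10-tetraethyl-6-hydroperoxytetradeca-2,7,11-trienoate | CC/C=C/[C@H](CC)C/C(=C/[C@](OO)(CC)C[C@@H](CC)/C=C/C(=O)OC)CC | intermediate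
22 | methyl 2-{(3S,4R,6S)-6-[(1E,4R,5E)-2,4-diethylocta-1,5-dien-1-yl]-4,6-diethyl-1,2-dioxan-3-yl}acetate | CC/C=C/[C@H](CC)C/C(=C/[C@]1(CC)C[C@@H](CC)[C@H](CC(=O)OC)OO1)CC | intermediate
23 | 2-{(3S,4R,6S)-6-[(1E,4R,5E)-2,4-diethylocta-1,5-dien-1-yl]-4,6-diethyl-1,2-dioxan-3-yl}acetic acid | CC/C=C/[C@H](CC)C/C(=C/[C@]1(CC)C[C@@H](CC)[C@H](CC(=O)O)OO1)CC | target

**Totals**
Total step count: 11. Longest linear sequence: 7 steps (steps 1, 2, 3, 4, 9, 10, 11 from 1; the side-chain branch 5, 6, 7, 8, 9, 10, 11 is equally long).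

**Three steps most likely to fail**

Step 4 (ring expansion on an α-silyloxy cyclobutanol, a substrate class not yet shown for this cobalt/O2 reaction). Risks are loss of the silyl group from hydroperoxide 6 with collapse to the aldehyde, and slow alkoxy-radical formation. The fallback sets out from ketone 1 and comes back at ester 22. The same chiral lithium amide followed by PhNTf2 gives (R)-3-ethylcyclobut-1-en-1-yl trifluoromethanesulfonate F1. Fe(acac)3-catalysed coupling with EtMgBr gives (R)-1,3-diethylcyclobut-1-ene F2. Ozonolysis in CH2Cl2/MeOH at −78 °C expands the ring by Criegee cleavage: methanol traps the ketone oxide and the hydroperoxide closes on the aldehyde, giving (4R)-4,6-diethyl-6-methoxy-1,2-dioxan-3-ol F3. Ph3P=CHCO2Me opens it to methyl (2E,4R)-4-ethyl-6-hydroperoxy-6-methoxyoct-2-enoate F4, which Et2NH in CF3CH2OH closes to methyl 2-[(3S,4R)-4,6-diethyl-6-methoxy-1,2-dioxan-3-yl]acetate F5. The step 9 coupling with 17 and BF3·OEt2, now with loss of the methoxy group, then gives 22, so this fallback still depends on the new step.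

Step 9 (the proposed new alkenylation). Risks are proton loss from the peroxycarbenium ion to a dioxene, bridging of the cation by the C3 silyloxy oxygen to an ozonide-type bicycle, protodeboronation, E/Z leakage, and re-ionisation of the tertiary allylic C6–O bond of the product. The fallback uses known reactions only, gives no control at C6, sets out from cyclobutanol 5 and iodide 14, and comes back at hydroperoxide 21. TBAF frees (2S,3R)-1,3-diethylcyclobutane-1,2-diol F6, and Pb(OAc)4 cleaves the glycol to (R)-2-ethyl-4-oxohexanal F7. Aldehyde-selective Wittig reaction with Ph3P=CHCO2Me gives methyl (2E,4R)-4-ethyl-6-oxooct-2-enoate F8. Alkenyllithium 15 (from 14 and t-BuLi) is transmetalated with CeCl3 to [(1E,4R,5E)-2,4-diethylocta-1,5-dien-1-yl]cerium dichloride F9, which adds 1,2 to the ketone to give methyl (2E,4R,7E,10R,11E)-4,6,8,10-tetraethyl-6-hydroxytetradeca-2,7,11-trienoate F10. Acid-catalysed perhydrolysis (50% H2O2, cat. H2SO4, Et2O, 0 °C) of this tertiary allylic alcohol gives 21, which is cyclised as in step 10. The diastereomers are separated after ring closure.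

Step 10 (telescoped unmasking, Wittig reaction and oxa-Michael closure). Risks are epimerisation of the α-branched aldehyde (C4) in the open form of 20, attack of the ylide on the free hydroperoxide, and incomplete trans selectivity at C3. The fallback sets out from lactol 20, isolated after the fluoride step, and comes back at 21. Amine-catalysed Doebner–Knoevenagel condensation with monomethyl malonate (DMAP, DMF, 23 °C) replaces the phosphorus ylide. It gives (4R,6S,7E,10R,11E)-4,6,8,10-tetraethyl-6-hydroperoxy-2-(methoxycarbonyl)tetradeca-2,7,11-trienoic acid F11, which decarboxylates under the same conditions to 21. Et2NH in CF3CH2OH then closes 21 to 22.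

**Further compounds**
F1 | step 4 | (R)-3-ethylcyclobut-1-en-1-yl trifluoromethanesulfonate | CC[C@H]1C=C(OS(=O)(=O)C(F)(F)F)C1
F2 | step 4 | (R)-1,3-diethylcyclobut-1-ene | CC[C@H]1C=C(CC)C1
F3 | step 4 | (4R)-4,6-diethyl-6-methoxy-1,2-dioxan-3-ol | CCC1(OC)C[C@@H](CC)C(O)OO1
F4 | step 4 | methyl (2E,4R)-4-ethyl-6-hydroperoxy-6-methoxyoct-2-enoate | CCC(OC)(OO)C[C@@H](CC)/C=C/C(=O)OC
F5 | step 4 | methyl 2-[(3S,4R)-4,6-diethyl-6-methoxy-1,2-dioxan-3-yl]acetate | CCC1(OC)C[C@@H](CC)[C@H](CC(=O)OC)OO1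
F6 | step 9 | (2S,3R)-1,3-diethylcyclobutane-1,2-diol | CCC1(O)C[C@@H](CC)[C@@H]1O
F7 | step 9 | (R)-2-ethyl-4-oxohexanal | CCC(=O)C[C@@H](CC)C=O
F8 | step 9 | methyl (2E,4R)-4-ethyl-6-oxooct-2-enoate | CCC(=O)C[C@@H](CC)/C=C/C(=O)OC
F9 | step 9 | [(1E,4R,5E)-2,4-diethylocta-1,5-dien-1-yl]cerium dichloride | CC/C=C/[C@H](CC)C/C(=C/[Ce](Cl)Cl)CC
F10 | step 9 | methyl (2E,4R,7E,10R,11E)-4,6,8,10-tetraethyl-6-hydroxytetradeca-2,7,11-trienoate | CC/C=C/[C@H](CC)C/C(=C/C(O)(CC)C[C@@H](CC)/C=C/C(=O)OC)CC
F11 | step 10 | (4R,6S,7E,10R,11E)-4,6,8,10-tetraethyl-6-hydroperoxy-2-(methoxycarbonyl)tetradeca-2,7,11-trienoic acid | CC/C=C/[C@H](CC)C/C(=C/[C@](OO)(CC)C[C@@H](CC)C=C(C(=O)O)C(=O)OC)CC
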